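The numbers in the tables are simulated with constants of no real substance, and the scatter is random.

At early times G was still climbing in both earlier runs, from 9.8% to 17.1% in the noon run and from 31.5% to 50.0% in the autumn run, so I looked to their last readings to see where X stopped.

the same everywhere: D 1.6 mM; L 0.27 mM
- noon: X 0.54 M; run made earlier
- autumn: X 1.2 M; run made earlier
- Thursday's: X 0.80 M; time 2.5 d
- Monday's: X 0.80 M; time 0.60 d

| run | time / h | G / % |
|---|---|---|
| noon | 10.0 | 9.8 |
| noon | 20.0 | 17.1 |
| noon | 30.0 | 21.1 |
| noon | 40.0 | 22.8 |
| noon | 50.0 | 25.9 |
| autumn | 10.0 | 31.5 |
| autumn | 20.0 | 50.0 |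
| autumn | 30.0 | 59.2 |
| autumn | 40.0 | 62.3 |
| autumn | 50.0 | 64.2 |

(each reading ± 1 percentage point)

- the average divides the monomer in chains by the number of chains begun, living and dead together
- on the list of suspects stand: X + Z -> G + Z; G + Z -> X + Z; D + L -> E; X + D -> Z + G; D -> Q
- the earlier runs do not show the number of chains; that part of a forecast is a guess

1. which of the two ends with the longer chains by the average number of monomer units in a chain (chains begun, living or dead) ("neither" if they lie within 10%) (Thursday's / Monday's / neither)
2. average number of monomer units in a chain (chains begun, living or dead) at the end, Thursday's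
3. average number of monomer units in a chain (chains begun, living or dead) at the end, Monday's

The noon run ended with 0.400 M of X free and the autumn run with 0.430 M, although autumn was charged with twice as much. I therefore took the noon reading as the ceiling c_X, the free X at which the back step of the living end balances its forward step (the equilibrium monomer concentration). I treated that balance as the end of the run: G ends at the charge less this ceiling.

The time scales then made a ladder. First, I guessed that L takes its 0.27 mM of D early, leaving 1.33 mM of D as my count of chains, since the runs do not show chains.

Next, I read the autumn run, whose span to the ceiling is wider than noon's. Between its first two readings the gap closed at 0.0747 h⁻¹, and traced back, this gave a lag of 1.44 h, shorter than the relaxation time of 13.4 h.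

Last came the stopping times, with that rate assumed at 0.80 M. I reckoned 0.395 M of G for Thursday's and, for Monday's, stopped far earlier, 0.248 M. On my count of chains that meant lengths of 297 for Thursday's and 187 for Monday's.

The forecast chose the same flask but gave longer chains than mine, 715 and 415, on the ground that “Chain count is equal, so Thursday's chains are longer”.

The computed answer was Thursday's, with 367 against 221.

    X + Z → G + Z, rate k1*[Z]*[X] (k = 62.0 L mol⁻¹ h⁻¹)
    G + Z → X + Z, rate k2*[Z] as long as [G] is above zero (k = 25.0 h⁻¹)
    D + L → E (k = 9800 L mol⁻¹ h⁻¹)
    X + D → Z + G (k = 1.10 L mol⁻¹ h⁻¹)
    D → Q (k = 0.220 h⁻¹)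

Thursday's held c_Z at 0.00106 M at the asked time, 79.7% of my count of chains. Thursday's charge less the ceiling, divided by that c_Z, gives 377, and Monday's, left until 6.00 d, reached 374.

In the neighbour of Thursday's charged with 1.4 M of X, the ceiling puts 71.4% of the charge into chains. The computed flask held G at 70.2% after 2.50 d, with a length of 846.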